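**Retrosynthetic overview**
- The C2–aryl bond is cut first. The target comes from 5-hydroxy-6,7-dimethoxychromone and 3,4-dimethoxyphenylboronic acid by an enantioselective 1,4-arylation that de-aromatises the γ-pyrone ring. This sets the only stereocentre in the last step, with no protecting groups.
- 5-Hydroxy-6,7-dimethoxychromone comes from peri-selective O-demethylation of 5,6,7-trimethoxychromone. That chromone comes from one-carbon insertion and O1–C2 closure on 2-hydroxy-4,5,6-trimethoxyacetophenone, all in one pot.
- The acetophenone comes from C-acetylation of mirror-symmetric 3,4,5-trimethoxyphenol at one of its two equivalent ortho carbons.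
- Rings A and B are bought intact. Ring C is closed in step 2 as an aromatic pyrone and saturated at C2–C3 in step 3.

Assumption: the facial sense of the Rh/(S)-biaryl-bisphosphine catalyst is carried over from cyclic enones, where (S)-ligands of this family place the aryl group on the face that corresponds to 2S here. If the first run gives the 2R antipode (chiral HPLC, CD), the (R)-ligand is used with no other change.

**Step 1**
Reactants: 1 3,4,5-trimethoxyphenol
Product: 2 1-(2-hydroxy-4,5,6-trimethoxyphenyl)ethan-1-one
Conditions: AcOH, BF3·OEt2 (3 equiv), 90 °C, 2.5 h; then H2O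
Reagents that add atoms: acetic acid, CC(=O)O
Why: Friedel–Crafts C-acylation through the O-acetate/Fries manifold, in which the para position of 1 is blocked and its two ortho carbons are related by the mirror plane of the ring, so only one ketone can form, and it is held as a BF2 chelate (hydrolysed on work-up) that shuts off a second acylation.

**Step 2**
Reactants: 2 1-(2-hydroxy-4,5,6-trimethoxyphenyl)ethan-1-one
Product: 5 5-hydroxy-6,7-dimethoxy-4H-chromen-4-one, via enaminone 3 (not isolated), via 5,6,7-trimethoxychromone 4 (not isolated)
Conditions: DMF-DMA (2 equiv), PhMe, 100 °C, 3 h; evaporate; then conc. HCl/EtOH (ca. 3 M), reflux, 24–36 h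
Reagents that add atoms: N,N-dimethylformamide dimethyl acetal, COC(OC)N(C)C
Why: Condensation of the methyl ketone with DMF-DMA gives vinylogous amide 3, acid then drives addition–elimination of the single free phenol at the β-carbon with loss of dimethylamine (enaminone route to chromones, only one regiochemistry possible) to give aromatic γ-pyrone 4, and on continued reflux the C4-protonated form (a 4-hydroxybenzopyrylium ion) exposes only the peri 5-OMe to SN2 attack by chloride, which is the selective acid 5-O-demethylation known for polymethoxylated flavones and stops at the hydrogen-bonded 5-OH.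

**Step 3**
Reactants: 5 5-hydroxy-6,7-dimethoxy-4H-chromen-4-one, 6 (3,4-dimethoxyphenyl)boronic acid (2.5 equiv)
Product: 7 (2S)-2-(3,4-dimethoxyphenyl)-5-hydroxy-6,7-dimethoxy-2,3-dihydro-4H-chromen-4-one
Conditions: [Rh(OH)(cod)]2 (1.5 mol %), (S)-MeO-F12-BIPHEP (3.3 mol %), PhMe, 30 °C, 12 h; neutral work-up
Reagents that add atoms: none
Why: Hayashi–Miyaura reaction (Rh(I)-catalysed asymmetric 1,4-addition of an arylboronic acid) used dearomatively: transmetalation gives an aryl–Rh(bisphosphine) species, the (S)-biaryl ligand lets the γ-pyrone bind only through the Re face of C2, syn-carborhodation of C2=C3 destroys the pyrylium-olate delocalisation of ring C and fixes C2 as S, water from the boronic acid/boroxine equilibrium protonates the oxa-π-allyl rhodium, and because the medium is base-free and the 5-OH is left free (its hydrogen bond to C4=O also raises the electrophilicity of C2) the product is the target itself with no retro-oxa-Michael path to racemise.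

**Compound list**
1 | 3,4,5-trimethoxyphenol | COc1cc(O)cc(OC)c1OC | starting material
2 | 1-(2-hydroxy-4,5,6-trimethoxyphenyl)ethan-1-one | CC(=O)c1c(O)cc(OC)c(OC)c1OC | intermediate
3 | (E)-3-(dimethylamino)-1-(2-hydroxy-4,5,6-trimethoxyphenyl)prop-2-en-1-one | CN(C)/C=C/C(=O)c1c(O)cc(OC)c(OC)c1OC | intermediate
4 | 5,6,7-trimethoxy-4H-chromen-4-one | O=c1ccoc2cc(OC)c(OC)c(OC)c12 | intermediate
5 | 5-hydroxy-6,7-dimethoxy-4H-chromen-4-one | O=c1ccoc2cc(OC)c(OC)c(O)c12 | intermediate
6 | (3,4-dimethoxyphenyl)boronic acid | COc1ccc(B(O)O)cc1OC | starting material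
7 | (2S)-2-(3,4-dimethoxyphenyl)-5-hydroxy-6,7-dimethoxy-2,3-dihydro-4H-chromen-4-one | COc1ccc([C@@H]2CC(=O)c3c(cc(OC)c(OC)c3O)O2)cc1OC | target

**Step count and risks**

Total step count: 3. Longest linear sequence: 3 (1 → 2 → 5 → 7).

**Step 3 is most at risk.**
- Three oxygen donors and the aromatic stabilisation of the pyrone make 5 a poor acceptor.
- The 5-OH/4-C=O pair can bind rhodium like an acetylacetonate and slow transmetalation.
- The electron-rich boronic acid 6 protodeboronates.

The fallback sets out from 5 (with 6) and returns at 7. It sets the stereocentre by hydride delivery instead of aryl delivery. An aerobic Pd(II)-catalysed oxidative boron-Heck arylation at C2 (Pd(TFA)2, 1,10-phenanthroline, O2, DMF, 80 °C) keeps the pyrone aromatic. It gives the flavone 2-(3,4-dimethoxyphenyl)-5-hydroxy-6,7-dimethoxy-4H-chromen-4-one F1. A copper hydride asymmetric conjugate reduction then converts F1 into 7. Conditions are Cu(OAc)2, the DTBM-SEGPHOS antipode that gives 2S, (EtO)2MeSiH, t-BuOH, PhMe, 0 °C, with a mild NH4F work-up.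

**Step 2 is next.** Long reflux of a 2-unsubstituted chromone in aqueous ethanolic HCl may hydrate and deformylate the pyrone, or may begin to cleave the 6-OMe. The fallback sets out from 4, isolated by stopping the acid treatment after 1 h, and returns at 7. It moves the demethylation behind the C–C bond formation.
- Compound 4 is arylated with 6 under the catalyst of step 3 to give (2S)-2-(3,4-dimethoxyphenyl)-5,6,7-trimethoxy-2,3-dihydro-4H-chromen-4-one F2.
- The 5-OMe is then removed by chelation-controlled cleavage with BCl3 (1.1 equiv, CH2Cl2, −78 °C, cold quench).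
- The ee must be checked afterwards, because the electron-rich benzylic C2–O bond is sensitive to Lewis acid.

**Step 1 is the least risky.** BF3 at 90 °C can still over-react and cleave the methoxy group ortho to the new ketone. That would give a 2,6-dihydroxy ketone, which would later cyclise in two directions. The fallback sets out from 1 and returns at 4. It forms O1–C2 before the C–C bond.
- DABCO-catalysed oxa-Michael addition of 1 to ethyl propiolate (CH2Cl2, rt) gives ethyl (E)-3-(3,4,5-trimethoxyphenoxy)prop-2-enoate F3.
- LiOH in THF/H2O gives (E)-3-(3,4,5-trimethoxyphenoxy)prop-2-enoic acid F4.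
- Eaton's reagent at 60 °C closes the ring by intramolecular Friedel–Crafts acylation at either of the two equivalent ortho carbons to give 4.
- Compound 4 is then refluxed in ethanolic HCl, as in the second half of step 2, to reach 5.

**Further compounds**
F1 | step 3 | 2-(3,4-dimethoxyphenyl)-5-hydroxy-6,7-dimethoxy-4H-chromen-4-one | COc1ccc(-c2cc(=O)c3c(O)c(OC)c(OC)cc3o2)cc1OC
F2 | step 2 | (2S)-2-(3,4-dimethoxyphenyl)-5,6,7-trimethoxy-2,3-dihydro-4H-chromen-4-one | COc1ccc([C@@H]2CC(=O)c3c(cc(OC)c(OC)c3OC)O2)cc1OC
F3 | step 1 | ethyl (E)-3-(3,4,5-trimethoxyphenoxy)prop-2-enoate | CCOC(=O)/C=C/Oc1cc(OC)c(OC)c(OC)c1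
F4 | step 1 | (E)-3-(3,4,5-trimethoxyphenoxy)prop-2-enoic acid | OC(=O)/C=C/Oc1cc(OC)c(OC)c(OC)c1
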